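**Retr­osynthetic overview**
1. Oblongifolin B ⇒ remove two aryl silyl ethers and cut C1–C8. This gives a pyran-fused, dearomatised acylphloroglucinol. The tertiary C8 cation of the biosynthesis is released from its O4–C8 bond and captured by C1, which closes carbocycle B of the bicyclo[3.3.1]nonane between two quaternary carbons.
2. Pyran ⇒ cut O4–C8. This gives a monocyclic polyprenylated acylphloroglucinol with an isopropenyl-terminated C15 chain at C5. Only its single 1,1-disubstituted alkene is addressed, so all prenyl and geranyl groups are in place from the start.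
3. ⇒ cut C5–C6. Alkylative dearomatisation of the symmetric 3,5-diprenylmaclurin nucleus with an enantiopure primary triflate (the geranyl homologue of lavandulol), the laboratory version of dearomatising prenyl transfer.
4. Nucleus ⇒ phloroglucinol + 3,4-dihydroxybenzonitrile + 2 prenyl bromide. Chain ⇒ senecioyl chloride + geranyl bromide on an Evans auxiliary, which sets C7.
5. Ring order: ring A (phloroglucinol, bought) → temporary pyran (cation reservoir) → carbocycle B.

Assumption: PPAP numbering is kept for all precursors (C1 bridgehead next to C8 = CMe2, C2–C4 enolised triketone with the aroyl group on C3, C5 other bridgehead, C6 CH2, C7 geranyl-bearing CH, C9 bridging ketone; O2, O4, O9 are the oxygens on those carbons), and enol tautomers are drawn arbitrarily.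

**Step 1**
Reactants: 1 phloroglucinol; 2 3,4-dihydroxybenzonitrile
Product: 3 maclurin [(3,4-dihydroxyphenyl)(2,4,6-trihydroxyphenyl)methanone]
Conditions: HCl (g), ZnCl2, Et2O, 0 °C; then H2O, reflux
Reagents that add atoms: water, O
Why: Houben–Hoesch acylation: the HCl/ZnCl2-activated nitrile attacks the very electron-rich phloroglucinol once (the ketiminium salt precipitates and deactivates the ring), the free catechol is inert under these acidic conditions, and boiling water hydrolyses the ketimine to the benzophenone; no stereocentre.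

**Step 2**
Reactants: 3 maclurin; 4 prenyl bromide (2.1 equiv)
Product: 5 3,5-diprenylmaclurin [(3,4-dihydroxyphenyl)[2,4,6-trihydroxy-3,5-bis(3-methylbut-2-enyl)phenyl]methanone]
Conditions: Na2B4O7·10H2O, KOH, H2O, argon, 0 °C → rt; then 1 M HCl
Reagents that add atoms: none
Why: Aqueous alkaline C-alkylation of an acylphloroglucinolate (the laboratory counterpart of aromatic prenyl transfer): in water the hydrogen-bonded oxygens are poor nucleophiles so the soft allylic bromide is taken up at the two free ring carbons, while the catechol is masked in situ as its anionic borate ester, a trick known from selective flavonoid alkylation, and is released on acidification; no stereocentre.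

**Step 3**
Reactants: 5 3,5-diprenylmaclurin
Product: 6 3',4'-bis-O-TBS-3,5-diprenylmaclurin
Conditions: TBSCl (2.2 equiv), imidazole, DMF, 0 °C
Reagents that add atoms: tert-butyldimethylsilyl chloride, CC(C)(C)[Si](C)(C)Cl
Why: Silyl ether protection under steric and hydrogen-bond control: only the two unhindered catechol hydroxyls react, because O2-H and O4-H are chelated to the ketone and O9-H is flanked by two prenyl groups; no stereocentre.

**Step 4**
Reactants: 7 (S)-4-benzyloxazolidin-2-one; 8 3-methylbut-2-enoyl chloride
Product: 9 (S)-4-benzyl-3-(3-methylbut-2-enoyl)oxazolidin-2-one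
Conditions: n-BuLi, THF, −78 °C; then 8, −78 → 0 °C
Reagents that add atoms: none
Why: N-acylation of the lithiated Evans oxazolidinone by the acid chloride; the auxiliary stereocentre is untouched.

**Step 5**
Reactants: 9 N-senecioyl oxazolidinone; 10 geranyl bromide
Product: 11 (S)-4-benzyl-3-[(2S,4E)-5,9-dimethyl-2-(prop-1-en-2-yl)deca-4,8-dienoyl]oxazolidin-2-one
Conditions: NaN(SiMe3)2, THF, −78 °C; then 10, −78 → −40 °C
Reagents that add atoms: none
Why: Evans asymmetric alkylation in its deconjugative form: γ-deprotonation gives the chelated Z-configured sodium dienolate, which reacts at the α-carbon on the face opposite the benzyl group, so geranyl bromide sets the future C7 (S in 11, the same spatial arrangement as 7R in the target, dr above 20:1 expected) and moves the alkene out of conjugation into the isopropenyl group.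

**Step 6**
Reactants: 11 alkylated imide
Product: 12 (2S,4E)-5,9-dimethyl-2-(prop-1-en-2-yl)deca-4,8-dien-1-ol
Conditions: LiBH4, MeOH (1 equiv), Et2O, 0 °C
Reagents that add atoms: none
Why: Reductive cleavage of the imide by borohydride attack at the exocyclic carbonyl; the non-conjugated alkenes are inert, the α-centre is not enolised at 0 °C so its configuration is kept, and the auxiliary 7 is recovered.

**Step 7**
Reactants: 12 C15 alcohol; 6 bis-TBS diprenylmaclurin
Product: 14 (5R,7R)-dearomatised acylphloroglucinol [2-aroyl-3,5-dihydroxy-4,6-diprenylcyclohexa-2,4-dienone carrying the C15 chain CH2-CH(geranyl)-C(CH3)=CH2 on the quaternary carbon C5], via primary triflate 13 (not isolated)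
Conditions: Tf2O, 2,6-lutidine, CH2Cl2, −78 °C; cold solution added to 6 + LiN(SiMe3)2 (3.1 equiv), THF–toluene, −78 → 0 °C; 1 M HCl quench
Reagents that add atoms: triflic anhydride, O=S(=O)(OS(=O)(=O)C(F)(F)F)C(F)(F)F (its CF3SO2 group is held only by 13)
Why: Alkylative dearomatisation: the lithium trianion of the symmetric nucleus is C-alkylated by the primary triflate at a prenyl-bearing carbon (C1 and C5 are equivalent so there is no regiochemical issue, and lithium in a weakly polar medium favours C- over O-attack), C7 is carried in unchanged, whereas the new quaternary centre C5 receives no useful induction from C7 across the freely rotating CH2 (about 1:1) so the 5R epimer is separated by chromatography.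

**Step 8**
Reactants: 14 dearomatised acylphloroglucinol
Product: 15 (5R,7R)-pyran [O4 bonded to C8, ring O4-C8(CH3)2-C7H(geranyl)-C6H2-C5-C4, free enol at O9]
Conditions: [N,N'-bis(3,5-di-tert-butylsalicylidene)-1,2-cyclohexanediaminato]cobalt (C36H52CoN2O2, divalent cobalt, 5 mol%), N-fluoro-2,4,6-trimethylpyridinium triflate (1.5 equiv), (Me2SiH)2O (1.5 equiv), PhCF3, 0 °C → rt, argon
Reagents that add atoms: none
Why: Metal-hydride hydrogen-atom-transfer/radical–polar crossover Markovnikov hydroalkoxylation (Mukaiyama-type): the bulky cobalt hydride delivers H only to the unhindered 1,1-disubstituted alkene while the four trisubstituted alkenes are much slower, oxidation gives the C8 cation equivalent under buffered non-acidic conditions, and it is trapped by enol oxygen O4 through a chair-like six-membered ring with the geranyl group equatorial and anti to the axial C5 prenyl (closure on O9 would make them 1,3-diaxial); no stereocentre is made or touched.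

**Step 9**
Reactants: 15 pyran
Product: 17 oblongifolin B, via bis-TBS oblongifolin B 16 (not isolated)
Conditions: TMSOTf (2.5 equiv), 2,6-di-tert-butyl-4-methylpyridine (3 equiv), CH2Cl2, −78 → −20 °C; MeOH, −20 °C; then Bu4NF, AcOH, THF, 0 °C
Reagents that add atoms: none
Why: Proposed new method: silylation of the free O9 enol gives a C1=C9 silyl enol ether and O-silylation of the vinylogous ester carbonyl turns the tertiary O4–C8 bond into a leaving group exactly as in the TMSOTf cleavage of tert-butyl esters, so the biosynthetic C8 tertiary cation is released under aprotic, proton-trapped conditions in which none of the four trisubstituted alkenes can be protonated; return to oxygen is reversible whereas capture by C1 (Reetz-type α-tert-alkylation of a silyl enol ether, the closest known reaction, here intramolecular through a chair with the geranyl group equatorial) is irreversible because the silyl group leaves O9, which closes ring B, joins the two quaternary carbons and fixes C1 as S because the chain tethered to C5 can reach C1 only from its own face, C5 and C7 staying untouched, after which methanol frees the enol and buffered fluoride removes the two aryl silyl ethers.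

**Compound list**

| No. | Name | SMILES | Role |
|---|---|---|---|
| 1 | phloroglucinol | Oc1cc(O)cc(O)c1 | starting material |
| 2 | 3,4-dihydroxybenzonitrile | N#Cc1ccc(O)c(O)c1 | starting material |
| 3 | maclurin | O=C(c1ccc(O)c(O)c1)c1c(O)cc(O)cc1O | intermediate |
| 4 | prenyl bromide | CC(C)=CCBr | starting material |
| 5 | 3,5-diprenylmaclurin | O=C(c1ccc(O)c(O)c1)c1c(O)c(CC=C(C)C)c(O)c(CC=C(C)C)c1O | intermediate |
| 6 | 3',4'-bis-O-TBS-3,5-diprenylmaclurin | O=C(c1ccc(O[Si](C)(C)C(C)(C)C)c(O[Si](C)(C)C(C)(C)C)c1)c1c(O)c(CC=C(C)C)c(O)c(CC=C(C)C)c1O | intermediate |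
| 7 | (S)-4-benzyloxazolidin-2-one | O=C1N[C@@H](Cc2ccccc2)CO1 | starting material |
| 8 | 3-methylbut-2-enoyl chloride | CC(C)=CC(=O)Cl | starting material |
| 9 | (S)-4-benzyl-3-(3-methylbut-2-enoyl)oxazolidin-2-one | CC(C)=CC(=O)N1[C@@H](Cc2ccccc2)COC1=O | intermediate |
| 10 | geranyl bromide | CC(C)=CCC/C(C)=C/CBr | starting material |
| 11 | (S)-4-benzyl-3-[(2S,4E)-5,9-dimethyl-2-(prop-1-en-2-yl)deca-4,8-dienoyl]oxazolidin-2-one | CC(C)=CCC/C(C)=C/C[C@@H](C(C)=C)C(=O)N1[C@@H](Cc2ccccc2)COC1=O | intermediate |
| 12 | (2S,4E)-5,9-dimethyl-2-(prop-1-en-2-yl)deca-4,8-dien-1-ol | CC(C)=CCC/C(C)=C/C[C@@H](C(C)=C)CO | intermediate |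
| 13 | (2S,4E)-5,9-dimethyl-2-(prop-1-en-2-yl)deca-4,8-dienyl triflate | CC(C)=CCC/C(C)=C/C[C@@H](C(C)=C)COS(=O)(=O)C(F)(F)F | intermediate |
| 14 | (5R,7R)-dearomatised acylphloroglucinol | O=C1C(C(=O)c2ccc(O[Si](C)(C)C(C)(C)C)c(O[Si](C)(C)C(C)(C)C)c2)=C(O)C(CC=C(C)C)=C(O)[C@@]1(CC=C(C)C)C[C@@H](C/C=C(\C)CCC=C(C)C)C(C)=C | intermediate |
| 15 | (5R,7R)-O4–C8 pyran | O=C1C(CC=C(C)C)=C(O)[C@@]2(CC=C(C)C)C[C@@H](C/C=C(\C)CCC=C(C)C)C(C)(C)OC2=C1C(=O)c1ccc(O[Si](C)(C)C(C)(C)C)c(O[Si](C)(C)C(C)(C)C)c1 | intermediate |
| 16 | (1S,5S,7R)-3',4'-bis-O-TBS oblongifolin B | CC(C)=CCC/C(C)=C/C[C@@H]1C[C@]2(CC=C(C)C)C(=O)[C@@](CC=C(C)C)(C(=O)C(C(=O)c3ccc(O[Si](C)(C)C(C)(C)C)c(O[Si](C)(C)C(C)(C)C)c3)=C2O)C1(C)C | intermediate |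
| 17 | (1S,5S,7R)-oblongifolin B | CC(C)=CCC/C(C)=C/C[C@@H]1C[C@]2(CC=C(C)C)C(=O)[C@@](CC=C(C)C)(C(=O)C(C(=O)c3ccc(O)c(O)c3)=C2O)C1(C)C | target |

Total step count: 9.
Longest linear sequence: 6 (steps 4, 5, 6, 7, 8, 9). The aromatic branch 1, 2, 3, 7, 8, 9 is equally long.

**Steps most likely to fail**

**Step 9.**
- Failure modes: proton loss from the C8 cation; a 1,2-hydride shift from C7 that would scramble C7; capture of the cation by the C5 prenyl alkene instead of the hindered C1.
- The fallback sets out from 14 and comes back at 16.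
- It gives up the pyran reservoir and the Lewis acid.
- 14 is exhaustively silylated (TBSOTf, 2,6-lutidine) to the bis(silyl enol ether) F1, which has no OH left.
- The C8 cation is then made directly and irreversibly from the isopropenyl group with the cobalt hydride, N-fluorocollidinium and silane system of step 8.
- The cation is now short-lived, and its nearest π-nucleophile is the C1=C9 silyl enol ether.
- Any isopropenyl alkene re-formed by proton loss re-enters the catalytic cycle.
- Aqueous work-up hydrolyses the remaining enol silyl ether and gives 16.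

**Step 7.**
- Failure modes: no control at C5, so half of the material is lost; competing O-alkylation.
- The fallback sets out from 5 and 12 and comes back at 16.
- It inverts the order of the two C–C bonds so that each new centre is made inside a ring.
- 5 is silylated at O9 as well (TBSOTf, 2,6-lutidine) to the tris-silyl ether F2.
- Mitsunobu etherification (PPh3, DIAD) with 12 puts the chain on one of the two equivalent chelated phenols and gives the O2 aryl ether F3.
- The cobalt hydride system of step 8 then closes C8 onto the prenylated ortho carbon C1. This is a dearomative intramolecular hydroarylation with no O-nucleophile in reach.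
- The closure runs through an O-tethered six-membered chair with the geranyl group equatorial and anti to the prenyl group that is pushed axial. This sets C1 from C7 and gives the tricyclic dienone F4.
- Lithium iodide in hot 2,6-lutidine removes the O9 silyl group and shuttles C6 from O2 (reversible O-alkylation) to C5 (irreversible C-alkylation).
- C5 can form only on the tethered face, which gives 16.

**Step 8.**
- Failure modes: attack of the cobalt hydride on a prenyl group; electrophilic fluorination of the enols by the N–F oxidant.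
- The fallback sets out from 12 and 6 and comes back at 15.
- It moves the alkene differentiation to the simple chain.
- 12 is hydrated at the isopropenyl group (Mukaiyama hydration: tris(dipivaloylmethanato)manganese, Mn(C11H19O2)3, PhSiH3, O2, i-PrOH) to the diol F5.
- Primary-selective triflation (Tf2O, 2,6-lutidine, −78 °C) gives the hydroxy triflate F6.
- Alkylative dearomatisation of 6 as in step 7 gives, after separation of the C5 epimer, the tertiary alcohol F7.
- Trifluoroacetylation (TFAA, 2,6-lutidine) followed by ionisation in CH2Cl2–(CF3)2CHOH closes O4 onto C8 and gives 15.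

**Further compounds**
F1 | step 9 | O2,O9-bis(TBS enol ether) of 14 | O=C1C(C(=O)c2ccc(O[Si](C)(C)C(C)(C)C)c(O[Si](C)(C)C(C)(C)C)c2)=C(O[Si](C)(C)C(C)(C)C)C(CC=C(C)C)=C(O[Si](C)(C)C(C)(C)C)[C@@]1(CC=C(C)C)C[C@@H](C/C=C(\C)CCC=C(C)C)C(C)=C
F2 | step 7 | O9,3',4'-tris-O-TBS-3,5-diprenylmaclurin | O=C(c1ccc(O[Si](C)(C)C(C)(C)C)c(O[Si](C)(C)C(C)(C)C)c1)c1c(O)c(CC=C(C)C)c(O[Si](C)(C)C(C)(C)C)c(CC=C(C)C)c1O
F3 | step 7 | O2 aryl ether of F2 with the (S)-C15 chain | O=C(c1ccc(O[Si](C)(C)C(C)(C)C)c(O[Si](C)(C)C(C)(C)C)c1)c1c(O)c(CC=C(C)C)c(O[Si](C)(C)C(C)(C)C)c(CC=C(C)C)c1OC[C@@H](C/C=C(\C)CCC=C(C)C)C(C)=C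
F4 | step 7 | tricyclic dienone with the C1–C8 bond and the O2–C6 tether | O=C1C(CC=C(C)C)=C(O[Si](C)(C)C(C)(C)C)[C@]2(CC=C(C)C)C(C)(C)[C@H](C/C=C(\C)CCC=C(C)C)COC2=C1C(=O)c1ccc(O[Si](C)(C)C(C)(C)C)c(O[Si](C)(C)C(C)(C)C)c1
F5 | step 8 | (2R,4E)-2-(2-hydroxypropan-2-yl)-5,9-dimethyldeca-4,8-dien-1-ol | CC(C)=CCC/C(C)=C/C[C@@H](C(C)(C)O)CO
F6 | step 8 | primary triflate of F5 | CC(C)=CCC/C(C)=C/C[C@@H](C(C)(C)O)COS(=O)(=O)C(F)(F)F
F7 | step 8 | (5R,7R)-dearomatised acylphloroglucinol with a tertiary alcohol at C8 | O=C1C(C(=O)c2ccc(O[Si](C)(C)C(C)(C)C)c(O[Si](C)(C)C(C)(C)C)c2)=C(O)C(CC=C(C)C)=C(O)[C@@]1(CC=C(C)C)C[C@@H](C/C=C(\C)CCC=C(C)C)C(C)(C)O
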